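The constants used here were set for the occasion; no experiment stands behind them.

Count before you run.

common to all: substrate 0.050 M; partner 0.0500 M; protic impurity 0.0250 M; time 50 h
- maple: temperature 75 °C
- ash: temperature 50 °C

    substrate → intermediate (k1 = 0.050 /h, Ea1 = 112 kJ/mol)
    partner + intermediate → product (k2 = 0.64 /M/h, Ea2 = 70.0 kJ/mol)
    partner + protic impurity → quenched reagent (k3 = 19 /M/h, Ea3 = 51.0 kJ/mol)
    substrate ⇌ dormant form (K4 = 16, k4 = 0.011 /h, Ea4 = 116 kJ/mol, ΔH4 = −36.0 kJ/mol)
    (constants at 50 °C)

- the list of constants is for 50 °C, to be carried to other temperatures by the activation energies and enthalpies

* which flask leads in amount of product, in percent of the substrate charged ("all alike" within 1.5 percentage points) (maple / ash / all alike)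
* how much product is there at the end, in percent of the substrate charged: maple
* how much product is there at the end, in percent of the substrate charged: ash

- At 50 °C the impurity's constant 19 /M/h is far larger than the coupling constant 0.64 /M/h, so I let the impurity take 0.0250 M of partner first in both flasks, leaving 0.0250 M. That is less than the substrate, so this leftover partner is the limiting reagent and the ceiling on product is 50.0% of the substrate charged.
- In ash, substrate leaves with 0.050 /h towards intermediate and 0.011 /h towards dormant form. So 82.0% of it becomes intermediate, 0.0410 M, after a delay of about 16.4 h.
- Suppose ash keeps that intermediate unspent for the remaining 33.6 h. Then N, the coupling constant times intermediate times time, is 0.881, the coupled share of leftover partner is 1 − exp(−N), and product reaches 29.3%.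
- Now suppose ash holds intermediate through those same hours at the lowest level that first version reaches, 0.0263 M. Product then reaches 21.6%, less than the first version's 29.3%. These two figures are estimates and not bounds, and I expect ash to end somewhere between them.
- So compute only the correction: charge intermediate with 0.5 of what the first version spent. This gives the coupling count N, the coupling constant times mean intermediate times time after the delay 0.724, and ash reaches 25.8%.
- Maple has coupling 6.5 times faster, a delay of 0.805 h, and a count of 5.66, which gives 49.8%.
- The forecast says maple leads, with 49.5% there and 25.5% in ash, where coupling “reaches only about half the cap”. My figures stand slightly above its figures.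
- The simulation gives maple in the lead, with 49.6% there and 25.5% in ash.
- At 10.6 h in ash, substrate's half-life towards intermediate was 14 h, shorter than intermediate's 46 h by coupling, and intermediate was being made 4.92 times faster than used up. The ash flask ended with 52.8% as intermediate and 25.5% as product, which goes with its count of 0.724, smaller than maple's 5.66. In the ash flask with 0.015 M of protic impurity, the ceiling is 70.0%, the count is 0.661, the reckoned product is 33.9%, and that flask held 33.3%.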